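**Retrosynthetic overview**

1. Locants: flavone numbering for rings A, C and B. In the side chain, C1'' is ArCH2, C2'' is the stereocentre and C3'' is the isopropenyl carbon. Backwards, the last moves are desilylation and then C3''=CH2 ⇒ C3''=O, so the isopropenyl group travels as an acetyl group.
2. The main disconnection is C8–C1'', giving unprotected apigenin and an achiral C9 α-substituted vinyl ketone. One amine-catalysed operation makes the bond, chooses C8 and sets C2'' (R) by enantioselective protonation.
3. Enabling feature: in ring A the C7(OH)=C8(H) enol unit is vinylogously tied (para, through C4a) to the ring-C carbonyl C4=O, which gives an acidic 7-OH and a carbon nucleophile at C8, reinforced by the para O5. In the chain, C2'' carries H next to C3'', so a C3'' ketone makes C1'' a Michael terminus and C2'' a protonation site.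
4. The enone ⇒ 4-bromo-2-methylbut-1-ene + diethyl (2-oxopropyl)phosphonate + formaldehyde (alkylation, Horner–Wadsworth–Emmons).
5. Ring order: rings A, B and C are bought in apigenin and none is built. The only ring formed is a temporary hemiketal pyran (O7–C3''), closed in the key step and opened one step later.

Key step: step 3

Step 3 uses the enantiomer of the diamine catalyst that protonates the Si face of C2''. Either enantiomer is available from the corresponding tert-leucine, and the sense of induction on this new arene class is checked by correlation.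

**Step 1**
Reactants: 1 4-bromo-2-methylbut-1-ene; 2 diethyl (2-oxopropyl)phosphonate
Product: 3 diethyl (6-methyl-2-oxohept-6-en-3-yl)phosphonate (racemic)
Conditions: NaH, THF, 0 °C; then 1, NaI (cat.), DMF co-solvent, 60 °C
Reagents that add atoms: none
Why: SN2 C-alkylation of the soft sodium enolate of a β-ketophosphonate, with iodide catalysis so that substitution outruns E2; the new stereocentre is racemic and is destroyed in step 2.

**Step 2**
Reactants: 3 diethyl (6-methyl-2-oxohept-6-en-3-yl)phosphonate
Product: 4 6-methyl-3-methylidenehept-6-en-2-one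
Conditions: 37% aq. HCHO, K2CO3, THF/H2O, 0 °C → rt; BHT added, used fresh
Reagents that add atoms: formaldehyde, C=O
Why: Horner–Wadsworth–Emmons olefination with formaldehyde under aqueous carbonate is the standard entry to α-substituted vinyl ketones, and no stereochemistry arises.

**Step 3**
Reactants: 4 6-methyl-3-methylidenehept-6-en-2-one; 5 apigenin (slight excess)
Product: 7 (9R)-5,8-dihydroxy-2-(4-hydroxyphenyl)-8-methyl-9-(3-methylbut-3-en-1-yl)-9,10-dihydro-4H,8H-pyrano[2,3-f]chromen-4-one (hemiketal, both C8 epimers), via open-chain (R)-ketone 6 (not isolated)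
Conditions: N1,N1-diethyl-3,3-dimethylbutane-1,2-diamine·TfOH (20 mol %, enantiomer chosen for the R configuration of 6), BHT (cat.), THF/DMSO 4:1, 30 °C
Reagents that add atoms: none
Why: Proposed new method: the primary amine of the catalyst condenses with 4 to a ketiminium ion whose counter-ion is the 7-phenoxide of 5 (the 7-OH, para to the C4a–C4=O acyl group, is acidic enough to serve as the co-acid), C8 attacks the terminal CH2 of the iminium ion, rearomatisation passes the C8 proton to the base, and the tertiary ammonium arm of the catalyst protonates the enamine carbon C2'' before hydrolysis releases 6. The closest known reaction type is the Friedel–Crafts conjugate addition/enantioselective enamine protonation of indoles with α-substituted acroleins and vinyl ketones under chiral primary–tertiary diamine catalysis, and the A-ring reactivity called on is the one seen when 5,7-dihydroxyflavonoids add through C6/C8 to acrolein and to Mannich iminium ions; what is new is a phenolic flavone as the arene. The only ring closed is the temporary pyran of 7, by reversible 6-exo-trig addition of O7 to the C3'' carbonyl. C2'' is set as R by intramolecular N–H delivery to the Si face of the enamine, the face left open by the tert-butyl group of the catalyst, while the hemiketal carbon is uncontrolled and is erased in step 4. The step needs C8 over C6, C over O and mono over bis alkylation: C8 is the position that iminium electrophiles take in 5,7-dihydroxyflavones (it is flanked by O7 and the substituent-free ring oxygen O1, C6 by two hydroxyls), aryl ether adducts revert by retro-oxa-Michael reaction, and closure to 7 masks the acidic 7-OH so that the product can no longer form the phenoxide. The same closure withdraws the ketone from the amine and should keep C2'' from racemising through a re-formed enamine.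

**Step 4**
Reactants: 7 hemiketal
Product: 8 7,4'-bis-O-(tert-butyldimethylsilyl)-8-[(2R)-2-acetyl-5-methylhex-5-en-1-yl]apigenin (5-OH free)
Conditions: TBSCl (2.5 equiv), imidazole (5 equiv), DMF, 0 °C → rt
Reagents that add atoms: tert-butyldimethylsilyl chloride, CC(C)(C)[Si](C)(C)Cl
Why: Ring–chain tautomerism re-exposes the acidic 7-OH, which is silylated (like the 4'-OH) much faster than the tertiary hemiketal OH or the chelated 5-OH, so the equilibrium drains to the open ketone, and imidazole is too weak a base to enolise C2'' (standard phenol silylation).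

**Step 5**
Reactants: 8 bis-silyl ketone
Product: 9 7,4'-bis-O-(tert-butyldimethylsilyl)-8-[(2R)-5-methyl-2-(prop-1-en-2-yl)hex-5-en-1-yl]apigenin
Conditions: Zn, CH2Br2, TiCl4 (reagent pre-formed in THF, 5 °C), excess, CH2Cl2, 0 °C → rt; NaHCO3 work-up
Reagents that add atoms: dibromomethane, BrCBr
Why: Takai–Lombardo methylenation uses a non-basic gem-dimetallic reagent known to convert α-stereogenic, enolisable ketones without epimerisation; it leaves the vinylogous-ester C4=O, the aryl silyl ethers and the alkenes alone, and the excess covers the free 5-OH.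

**Step 6**
Reactants: 9 bis-silyl ether of the target
Product: 10 8-[(2R)-5-methyl-2-(prop-1-en-2-yl)hex-5-en-1-yl]apigenin (target)
Conditions: TBAF (2.2 equiv), AcOH (2.2 equiv), THF, 0 °C
Reagents that add atoms: none
Why: Fluoride cleavage of aryl silyl ethers in an acetic-acid-buffered medium avoids the acid-induced chroman closure of the 7-OH onto the isopropenyl group and does not touch C2''.

**Compound list**

1 | 4-bromo-2-methylbut-1-ene | C=C(C)CCBr | starting material
2 | diethyl (2-oxopropyl)phosphonate | CCOP(=O)(CC(C)=O)OCC | starting material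
3 | diethyl (6-methyl-2-oxohept-6-en-3-yl)phosphonate (racemic) | CCOP(=O)(OCC)C(CCC(C)=C)C(C)=O | intermediate
4 | 6-methyl-3-methylidenehept-6-en-2-one | CC(=O)C(=C)CCC(C)=C | intermediate
5 | apigenin | O=c1cc(-c2ccc(O)cc2)oc2cc(O)cc(O)c12 | starting material
6 | 8-[(2R)-2-acetyl-5-methylhex-5-en-1-yl]apigenin (open keto form) | C=C(C)CC[C@H](Cc1c(O)cc(O)c2c(=O)cc(-c3ccc(O)cc3)oc12)C(C)=O | intermediate
7 | (9R)-5,8-dihydroxy-2-(4-hydroxyphenyl)-8-methyl-9-(3-methylbut-3-en-1-yl)-9,10-dihydro-4H,8H-pyrano[2,3-f]chromen-4-one (C8 epimers) | C=C(C)CC[C@@H]1Cc2c(cc(O)c3c(=O)cc(-c4ccc(O)cc4)oc23)OC1(C)O | intermediate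
8 | 7,4'-bis-O-TBS-8-[(2R)-2-acetyl-5-methylhex-5-en-1-yl]apigenin | C=C(C)CC[C@H](Cc1c(O[Si](C)(C)C(C)(C)C)cc(O)c2c(=O)cc(-c3ccc(O[Si](C)(C)C(C)(C)C)cc3)oc12)C(C)=O | intermediate
9 | 7,4'-bis-O-TBS-8-[(2R)-5-methyl-2-(prop-1-en-2-yl)hex-5-en-1-yl]apigenin | C=C(C)CC[C@H](Cc1c(O[Si](C)(C)C(C)(C)C)cc(O)c2c(=O)cc(-c3ccc(O[Si](C)(C)C(C)(C)C)cc3)oc12)C(=C)C | intermediate
10 | 8-[(2R)-5-methyl-2-(prop-1-en-2-yl)hex-5-en-1-yl]apigenin | C=C(C)CC[C@H](Cc1c(O)cc(O)c2c(=O)cc(-c3ccc(O)cc3)oc12)C(=C)C | target

Total step count: 6. Longest linear sequence: 6 steps (1/2 → 10), of which 4 steps start from apigenin.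

**Steps most likely to fail**

**Step 3.**
- What may go wrong:
  - The ketiminium/phenoxide pair may react too slowly in the polar medium that 5 needs.
  - Attack through C6 may compete.
  - Proton delivery from bulk phenol, instead of from the catalyst arm, may erode facial selectivity.
- Fallback (known chemistry, same C8–C1'' bond by Negishi coupling of an auxiliary-derived chain): it sets out from 5 and 1 and comes back at 10, so steps 3–6 are bypassed.
  - Aryl partner: from 5, NaH/SEMCl (DMF) gives 5,7,4'-tris-O-SEM-apigenin F1. NIS in DMF then gives its 8-iodide F2, since 5-O-alkylated 5,7-dioxygenated flavones iodinate at C8.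
  - Electrophile: from 1, a Finkelstein reaction (NaI, acetone) gives 4-iodo-2-methylbut-1-ene F3.
  - Auxiliary: (S)-4-benzyloxazolidin-2-one is acylated (n-BuLi, 3-methylbut-2-enoyl chloride) to the senecioyl imide F4.
  - Stereocentre: the sodium dienolate of F4 (NaHMDS, THF, −78 °C) is α-alkylated with F3 anti to the benzyl group (Evans alkylation, deconjugative) to give the (2S)-imide F5.
  - Chain end: LiBH4 gives the (S)-alcohol F6, and I2/PPh3/imidazole gives the (S)-iodide F7. Zn/LiCl in THF then gives the alkylzinc iodide F8.
  - Coupling and release: Pd/RuPhos-catalysed coupling of F8 with F2 gives the tris-O-SEM target F9. TBAF (THF/DMPU, 60 °C) then gives 10.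

**Step 5.**
- What may go wrong:
  - Lewis-acid-induced loss of the 7-O-silyl group, with re-closure to the hemiketal.
  - Carbonyl-ene closure of the ketone onto the remote methallyl terminus.
  - Enolisation at C2''.
- Fallback (Peterson olefination): it sets out from 8 and comes back at 9. Me3SiCH2MgCl/CeCl3 (THF, −78 °C, excess to cover the 5-OH) adds as a non-basic organocerium reagent to give the β-hydroxysilane F10 (carbinol epimers). KHMDS (THF, 0 °C) triggers syn-elimination to 9. Any partly desilylated material is carried into step 6.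

**Step 1.**
- What may go wrong: E2 loss of HBr from the homoallylic bromide, O-alkylation and double alkylation.
- Fallback (polarity of 1 reversed): it sets out from 1 and comes back at 4, so steps 1 and 2 are bypassed. Mg in THF gives 3-methylbut-3-enylmagnesium bromide F11. CuI-catalysed, alkoxide-directed carbomagnesiation of but-3-yn-2-ol places the alkyl group on the internal alkyne carbon and gives 6-methyl-3-methylidenehept-6-en-2-ol F12. Dess–Martin oxidation then gives 4.

**Further compounds**

F1 | step 3 | 5,7,4'-tris-O-[2-(trimethylsilyl)ethoxymethyl]apigenin | O=c1cc(-c2ccc(OCOCC[Si](C)(C)C)cc2)oc2cc(OCOCC[Si](C)(C)C)cc(OCOCC[Si](C)(C)C)c12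
F2 | step 3 | 8-iodo-5,7,4'-tris-O-SEM-apigenin | O=c1cc(-c2ccc(OCOCC[Si](C)(C)C)cc2)oc2c(I)c(OCOCC[Si](C)(C)C)cc(OCOCC[Si](C)(C)C)c12
F3 | step 3 | 4-iodo-2-methylbut-1-ene | C=C(C)CCI
F4 | step 3 | (S)-4-benzyl-3-(3-methylbut-2-enoyl)oxazolidin-2-one | CC(C)=CC(=O)N1[C@@H](Cc2ccccc2)COC1=O
F5 | step 3 | (S)-4-benzyl-3-[(2S)-5-methyl-2-(prop-1-en-2-yl)hex-5-enoyl]oxazolidin-2-one | C=C(C)CC[C@H](C(=O)N1[C@@H](Cc2ccccc2)COC1=O)C(=C)C
F6 | step 3 | (2S)-5-methyl-2-(prop-1-en-2-yl)hex-5-en-1-ol | C=C(C)CC[C@H](CO)C(=C)C
F7 | step 3 | (3S)-3-(iodomethyl)-2,6-dimethylhepta-1,6-diene | C=C(C)CC[C@H](CI)C(=C)C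
F8 | step 3 | [(2S)-5-methyl-2-(prop-1-en-2-yl)hex-5-en-1-yl]zinc iodide | C=C(C)CC[C@H](C[Zn]I)C(=C)C
F9 | step 3 | 5,7,4'-tris-O-SEM-8-[(2R)-5-methyl-2-(prop-1-en-2-yl)hex-5-en-1-yl]apigenin | C=C(C)CC[C@H](Cc1c(OCOCC[Si](C)(C)C)cc(OCOCC[Si](C)(C)C)c2c(=O)cc(-c3ccc(OCOCC[Si](C)(C)C)cc3)oc12)C(=C)C
F10 | step 5 | 7,4'-bis-O-TBS-8-[(2R)-2-(2-hydroxy-1-trimethylsilylpropan-2-yl)-5-methylhex-5-en-1-yl]apigenin (carbinol epimers) | C=C(C)CC[C@H](Cc1c(O[Si](C)(C)C(C)(C)C)cc(O)c2c(=O)cc(-c3ccc(O[Si](C)(C)C(C)(C)C)cc3)oc12)C(C)(O)C[Si](C)(C)C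
F11 | step 1 | 3-methylbut-3-enylmagnesium bromide | C=C(C)CC[Mg]Br
F12 | step 1 | 6-methyl-3-methylidenehept-6-en-2-ol (racemic) | CC(O)C(=C)CCC(C)=C
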